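**Plan**

- Cuts (retrosynthesis): first the fifteen O–CH3 bonds, then the four C4–O bonds of the outer rings, then the hub–O bond to the chlorinated ring, then the two hub–O bonds to the arms. Each arm is cut at its biaryl C–C bond and then at its diaryl ether C–O bond.
- Enabling feature: every aromatic C–H of the target lies between two oxygen-bearing carbons. If the 4-OH is left off the four outer rings (the two O-linked 2,4,6-trihydroxyphenoxy rings A and the two C-linked 2,4,6-trihydroxyphenyl rings C), the four C4–H bonds that result are the only aromatic C–H bonds of the octamer with hydrogen on both neighbouring carbons.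
- Forward order: no ring is formed; eight ready-made benzene rings are joined. Arm: inner ring B + ring A (Ullmann ether), then ring C (ortho-lithiation, iodination, Suzuki coupling). Two arms go onto a 2,6-difluorobenzaldehyde hub (SNAr); formyl becomes hydroxyl (Dakin); the chlorinated ring is attached (Ullmann); fourfold C–H oxygenation; global demethylation.
- Stereochemistry: the target has no stereocentre and no stereogenic axis (each hindered biaryl axis carries a ring with identical 2- and 6-substituents), so nothing has to be set.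

Key step: step 10

In the names below, Ar stands for the arm aryl group 2,6-dimethoxy-3-(2,6-dimethoxyphenyl)-4-(2,6-dimethoxyphenoxy)phenyl, bonded through C1.

Step 1
Reactants: 1 4-bromo-2,6-dimethoxyphenol
Product: 2 5-bromo-1,3-dimethoxy-2-(methoxymethoxy)benzene
Conditions: NaH, MOMCl, DMF, 0 °C to rt
Reagents that add atoms: chloromethyl methyl ether, SMILES COCCl
Why: Williamson-type O-alkylation of the sodium phenoxide masks the hydroxyl destined for the hub as a methoxymethyl acetal, which tolerates the later copper, organolithium and palladium steps and is removable by acid without loss of a methyl ether.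

Step 2
Reactants: 2 5-bromo-1,3-dimethoxy-2-(methoxymethoxy)benzene; 3 2,6-dimethoxyphenol
Product: 4 5-(2,6-dimethoxyphenoxy)-1,3-dimethoxy-2-(methoxymethoxy)benzene
Conditions: CuI (10 mol %), picolinic acid (20 mol %), K3PO4, DMSO, 100 °C, Ar
Reagents that add atoms: none
Why: Ullmann diaryl ether synthesis, in which the hindered 2,6-dimethoxyphenoxide meets a bromide with hydrogen on both carbons next to C–Br (the pairing long used for methylated phlorethols), with picolinic acid keeping monovalent copper active for di-ortho-substituted phenols.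

Step 3
Reactants: 4 5-(2,6-dimethoxyphenoxy)-1,3-dimethoxy-2-(methoxymethoxy)benzene
Product: 6 1-(2,6-dimethoxyphenoxy)-2-iodo-3,5-dimethoxy-4-(methoxymethoxy)benzene, via aryllithium 5 (not isolated)
Conditions: n-BuLi (1.2 equiv), THF, 0 °C; then I2, −78 °C to rt
Reagents that add atoms: iodine, SMILES [I][I]; n-butyllithium, SMILES [Li]CCCC (its lithium is carried only by intermediate 5)
Why: Directed ortho-metalation: the only hydrogens flanked by two ether oxygens (methoxy and aryloxy) are the two symmetry-equivalent ones of ring B, so butyllithium should deprotonate there and not next to a single methoxy group of ring A, and iodine traps the aryllithium.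

Step 4
Reactants: 6 1-(2,6-dimethoxyphenoxy)-2-iodo-3,5-dimethoxy-4-(methoxymethoxy)benzene; 7 2,6-dimethoxyphenylboronic acid (2.5 equiv, in portions)
Product: 8 1,3-dimethoxy-2-(methoxymethoxy)-4-(2,6-dimethoxyphenyl)-5-(2,6-dimethoxyphenoxy)benzene
Conditions: Pd(OAc)2 (5 mol %), SPhos (10 mol %), K3PO4, toluene/H2O, 100 °C
Reagents that add atoms: none
Why: Suzuki–Miyaura coupling with SPhos-ligated zerovalent palladium, the established system for biaryls with four ortho substituents from 2,6-dimethoxyphenylboronic acid, the iodide giving oxidative addition fast enough to outrun protodeboronation of the excess boronic acid.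

Step 5
Reactants: 8 1,3-dimethoxy-2-(methoxymethoxy)-4-(2,6-dimethoxyphenyl)-5-(2,6-dimethoxyphenoxy)benzene
Product: 9 2,6-dimethoxy-3-(2,6-dimethoxyphenyl)-4-(2,6-dimethoxyphenoxy)phenol (ArOH)
Conditions: conc. HCl (cat.), MeOH, 50 °C
Reagents that add atoms: none
Why: Acid-catalysed acetal cleavage (transacetalisation to dimethoxymethane) frees the phenol, while aryl methyl ethers and diaryl ethers are stable to dilute acid in methanol.

Step 6
Reactants: 9 ArOH (2.3 equiv); 10 2,6-difluoro-4-methoxybenzaldehyde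
Product: 11 2,6-bis(ArO)-4-methoxybenzaldehyde
Conditions: Cs2CO3, DMSO, 110 °C, Ar
Reagents that add atoms: none
Why: Twofold nucleophilic aromatic substitution (addition–elimination), each fluoride being ortho to the formyl group that stabilises the Meisenheimer intermediate, a mode of C–O bond formation that tolerates a di-ortho-methoxy phenoxide well.

Step 7
Reactants: 11 2,6-bis(ArO)-4-methoxybenzaldehyde
Product: 13 2,6-bis(ArO)-4-methoxyphenol, via aryl formate 12 (not isolated)
Conditions: mCPBA (1.3 equiv), CH2Cl2, 0 °C to rt; then K2CO3 (3 equiv), MeOH, rt, Ar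
Reagents that add atoms: mCPBA, SMILES OOC(=O)c1cccc(Cl)c1
Why: Baeyer–Villiger (Dakin-type) oxidation, in which the electron-rich aryl group migrates in the Criegee intermediate to give the aryl formate that methanolysis cleaves, so the formyl carbon that activated step 6 is exchanged for the central hub oxygen.

Step 8
Reactants: 14 2-chloro-1,3-dimethoxybenzene
Product: 16 5-bromo-2-chloro-1,3-dimethoxybenzene, via pinacol boronate 15 (not isolated)
Conditions: [Ir(OMe)(cod)]2 (1 mol %), dtbpy (2 mol %), B2pin2 (0.55 equiv), THF, 80 °C; then CuBr2 (3 equiv), MeOH/H2O 1:1, 80 °C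
Reagents that add atoms: CuBr2, SMILES [Cu+2].[Br-].[Br-]; bis(pinacolato)diboron, SMILES CC1(C)OB(OC1(C)C)B1OC(C)(C)C(C)(C)O1 (its boron is carried only by intermediate 15)
Why: Sterically controlled iridium-catalysed C–H borylation takes the only C–H of 14 without an ortho substituent (C5) and copper-mediated bromodeboronation then gives the bromide, the aryl chloride being inert to both.

Step 9
Reactants: 13 2,6-bis(ArO)-4-methoxyphenol; 16 5-bromo-2-chloro-1,3-dimethoxybenzene (1.5 equiv)
Product: 17 2-(4-chloro-3,5-dimethoxyphenoxy)-5-methoxy-1,3-bis(ArO)benzene (pentadeca-O-methyl octamer lacking the four outer para oxygens)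
Conditions: CuI (20 mol %), picolinic acid (40 mol %), K3PO4, DMSO, 100 °C, Ar
Reagents that add atoms: none
Why: Ullmann diaryl ether synthesis pairing a hindered phenoxide with an aryl bromide that has hydrogen at both ortho positions, the favourable case for CuI/picolinic acid; C–Br reacts while the flanked C–Cl does not, and the absence of an oxidant spares the electron-rich phenol.

Step 10
Reactants: 17 2-(4-chloro-3,5-dimethoxyphenoxy)-5-methoxy-1,3-bis(ArO)benzene
Product: 19 tetraphenol of 17 (hydroxyl at C4 of each of the two 2,6-dimethoxyphenoxy and the two 2,6-dimethoxyphenyl rings; fifteen methyl ethers kept), via fourfold pinacol boronate 18 (not isolated)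
Conditions: [Ir(OMe)(cod)]2 (5 mol %), dtbpy (10 mol %), B2pin2 (6 equiv), THF, 80 °C; then NaBO3·4H2O, THF/H2O, rt
Reagents that add atoms: sodium perborate NaBO3, SMILES [Na+].[O-]OB=O; bis(pinacolato)diboron, SMILES CC1(C)OB(OC1(C)C)B1OC(C)(C)C(C)(C)O1 (its boron is carried only by intermediate 18)
Why: The trivalent iridium tris(boryl) complex (dtbpy)Ir(Bpin)3, formed from [Ir(OMe)(cod)]2, dtbpy and B2pin2, cleaves an aryl C–H bond through a crowded transition state, releases ArBpin by C–B reductive elimination and is regenerated by B2pin2. The closest known reaction type is the sterically governed C–H borylation of 1,3-disubstituted and 1,2,3-trisubstituted arenes at the carbon with hydrogen on both neighbours, followed in the same flask by oxidation of the arylboronate to the phenol. No ring closes and no stereocentre is formed; four aryl C–O bonds replace four C–H bonds. The step needs site selectivity among the eighteen aromatic C–H bonds of 17, and the substrate secures it: only C4–H of the four outer rings has no ortho substituent, whereas the two hub hydrogens, the single hydrogen of each ring B and the two hydrogens of the chlorinated ring each lie between two oxygen-bearing carbons, and H3/H5 of the outer rings sit next to a methoxy group (and next to Bpin once C4 has reacted). In the oxidation, hydroperoxide from perborate adds to boron and the aryl group shifts from boron to oxygen at the same carbon, so each hydroxyl appears exactly where boron was. The aryl chloride, the methyl ethers and the diaryl ethers are inert to the iridium boryl catalyst and to aqueous perborate.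

Step 11
Reactants: 19 tetraphenol with fifteen methyl ethers
Product: 20 CNP0275555.0
Conditions: BBr3 (excess), CH2Cl2, −78 °C to rt; then H2O, 0 °C; work-up under Ar
Reagents that add atoms: none
Why: Lewis acid ether cleavage, in which BBr3 complexes each methoxy oxygen and bromide attacks the methyl carbon (SN2), while the diaryl ether, biaryl and aryl–chlorine bonds offer no sp3 carbon and should survive; hydrolysis of the aryl borates then frees all nineteen hydroxyl groups.

**Compound list**

1 | 4-bromo-2,6-dimethoxyphenol | COc1cc(Br)cc(OC)c1O | starting material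
2 | 5-bromo-1,3-dimethoxy-2-(methoxymethoxy)benzene | COCOc1c(OC)cc(Br)cc1OC | intermediate
3 | 2,6-dimethoxyphenol | COc1cccc(OC)c1O | starting material
4 | 5-(2,6-dimethoxyphenoxy)-1,3-dimethoxy-2-(methoxymethoxy)benzene | COCOc1c(OC)cc(Oc2c(OC)cccc2OC)cc1OC | intermediate
5 | [6-(2,6-dimethoxyphenoxy)-2,4-dimethoxy-3-(methoxymethoxy)phenyl]lithium | [Li]c1c(OC)c(OCOC)c(OC)cc1Oc1c(OC)cccc1OC | intermediate
6 | 1-(2,6-dimethoxyphenoxy)-2-iodo-3,5-dimethoxy-4-(methoxymethoxy)benzene | COCOc1c(OC)cc(Oc2c(OC)cccc2OC)c(I)c1OC | intermediate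
7 | 2,6-dimethoxyphenylboronic acid | COc1cccc(OC)c1B(O)O | starting material
8 | 1,3-dimethoxy-2-(methoxymethoxy)-4-(2,6-dimethoxyphenyl)-5-(2,6-dimethoxyphenoxy)benzene | COCOc1c(OC)cc(Oc2c(OC)cccc2OC)c(-c2c(OC)cccc2OC)c1OC | intermediate
9 | 2,6-dimethoxy-3-(2,6-dimethoxyphenyl)-4-(2,6-dimethoxyphenoxy)phenol (ArOH) | COc1cc(Oc2c(OC)cccc2OC)c(-c2c(OC)cccc2OC)c(OC)c1O | intermediate
10 | 2,6-difluoro-4-methoxybenzaldehyde | COc1cc(F)c(C=O)c(F)c1 | starting material
11 | 2,6-bis(ArO)-4-methoxybenzaldehyde | COc1cc(Oc2c(OC)cc(Oc3c(OC)cccc3OC)c(-c3c(OC)cccc3OC)c2OC)c(C=O)c(Oc2c(OC)cc(Oc3c(OC)cccc3OC)c(-c3c(OC)cccc3OC)c2OC)c1 | intermediate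
12 | 2,6-bis(ArO)-4-methoxyphenyl formate | COc1cc(Oc2c(OC)cc(Oc3c(OC)cccc3OC)c(-c3c(OC)cccc3OC)c2OC)c(OC=O)c(Oc2c(OC)cc(Oc3c(OC)cccc3OC)c(-c3c(OC)cccc3OC)c2OC)c1 | intermediate
13 | 2,6-bis(ArO)-4-methoxyphenol | COc1cc(Oc2c(OC)cc(Oc3c(OC)cccc3OC)c(-c3c(OC)cccc3OC)c2OC)c(O)c(Oc2c(OC)cc(Oc3c(OC)cccc3OC)c(-c3c(OC)cccc3OC)c2OC)c1 | intermediate
14 | 2-chloro-1,3-dimethoxybenzene | COc1cccc(OC)c1Cl | starting material
15 | 2-(4-chloro-3,5-dimethoxyphenyl)-4,4,5,5-tetramethyl-1,3,2-dioxaborolane | COc1cc(B2OC(C)(C)C(C)(C)O2)cc(OC)c1Cl | intermediate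
16 | 5-bromo-2-chloro-1,3-dimethoxybenzene | COc1cc(Br)cc(OC)c1Cl | intermediate
17 | 2-(4-chloro-3,5-dimethoxyphenoxy)-5-methoxy-1,3-bis(ArO)benzene | COc1cc(Oc2c(OC)cc(Oc3c(OC)cccc3OC)c(-c3c(OC)cccc3OC)c2OC)c(Oc2cc(OC)c(Cl)c(OC)c2)c(Oc2c(OC)cc(Oc3c(OC)cccc3OC)c(-c3c(OC)cccc3OC)c2OC)c1 | intermediate
18 | fourfold pinacol boronate of 17 (Bpin at C4 of each outer ring) | COc1cc(Oc2c(OC)cc(Oc3c(OC)cc(B4OC(C)(C)C(C)(C)O4)cc3OC)c(-c3c(OC)cc(B4OC(C)(C)C(C)(C)O4)cc3OC)c2OC)c(Oc2cc(OC)c(Cl)c(OC)c2)c(Oc2c(OC)cc(Oc3c(OC)cc(B4OC(C)(C)C(C)(C)O4)cc3OC)c(-c3c(OC)cc(B4OC(C)(C)C(C)(C)O4)cc3OC)c2OC)c1 | intermediate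
19 | tetraphenol of 17 with fifteen methyl ethers (hydroxyl at C4 of each outer ring) | COc1cc(Oc2c(OC)cc(Oc3c(OC)cc(O)cc3OC)c(-c3c(OC)cc(O)cc3OC)c2OC)c(Oc2cc(OC)c(Cl)c(OC)c2)c(Oc2c(OC)cc(Oc3c(OC)cc(O)cc3OC)c(-c3c(OC)cc(O)cc3OC)c2OC)c1 | intermediate
20 | CNP0275555.0: 5-hydroxybenzene hub carrying 4-chloro-3,5-dihydroxyphenoxy at C2 and, at C1 and C3, two 2,6-dihydroxy-3-(2,4,6-trihydroxyphenyl)-4-(2,4,6-trihydroxyphenoxy)phenoxy arms | Oc1cc(O)c(Oc2cc(O)c(Oc3cc(O)cc(Oc4c(O)cc(Oc5c(O)cc(O)cc5O)c(-c5c(O)cc(O)cc5O)c4O)c3Oc3cc(O)c(Cl)c(O)c3)c(O)c2-c2c(O)cc(O)cc2O)c(O)c1 | target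

**Step count**

Total: 11 steps. Longest linear sequence: 10 steps (steps 1 to 7, then 9, 10 and 11); step 8 is a one-step side branch.

**Steps most likely to fail**

Step 9. The phenoxide oxygen of 13 is screened by two bulky ortho aryloxy arms and may not enter the coordination sphere of copper, so that bromide 16 is only reduced or recovered. The fallback changes the order in which the three hub ethers are made, attaching the chlorinated ring while the hub phenol is still small. It sets out from boronate 15 (made as in step 8, before the bromination) and from arm phenol 9. Boronate 15 is hydrolysed with NaIO4 and aqueous HCl to (4-chloro-3,5-dimethoxyphenyl)boronic acid F1. A Chan–Lam coupling (Cu(OAc)2, pyridine, 4 Å molecular sieves, CH2Cl2, air, rt) of F1 with purchased 2,6-dibromo-4-methoxyphenol, a 2,6-dihalophenol of the kind known to undergo this reaction, should give 1,3-dibromo-2-(4-chloro-3,5-dimethoxyphenoxy)-5-methoxybenzene F2. A twofold Ullmann coupling of F2 with 9 (CuI, picolinic acid, K3PO4, DMSO, 110 °C) comes back to the route at 17; steps 6 and 7 are then not needed.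

Step 10. Borylation may stall in the crowded octamer before every molecule has reacted at all four sites, which after oxidation would leave mixtures of partly hydroxylated products that are hard to separate. The fallback moves the same C–H oxygenation to the arm, where only two sites per molecule must react and the substrate is small. It sets out from 8 and comes back to the route at 20.
- Twofold borylation of 8 under the conditions of step 10 should give the bis(pinacol boronate) F3, oxidised in the flask with NaBO3 to the arm diphenol F4.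
- Methylation (MeI, K2CO3, acetone) gives the methoxymethyl-protected arm with 2,4,6-trimethoxy outer rings F5, and HCl in methanol frees the arm phenol F6.
- SNAr of F6 with 10 as in step 6 gives the bis(aryloxy)benzaldehyde F7; mCPBA gives the aryl formate F8 and methanolysis the hub phenol F9.
- Ullmann coupling of F9 with 16 as in step 9 gives the nonadeca-O-methyl octamer F10, and BBr3 as in step 11 gives 20.

Step 4. Protodeboronation of 7 may outrun transmetalation onto the congested arylpalladium iodide, so that 6 is consumed only by reduction. The fallback reverses the polarity of the biaryl coupling and uses no boron. It sets out from aryllithium 5 (step 3, before the iodine quench): transmetalation with ZnCl2 gives the arylzinc chloride F11, and Negishi coupling with purchased 2-bromo-1,3-dimethoxybenzene (Pd2(dba)3, RuPhos, THF, 70 °C) comes back to the route at 8, bypassing iodide 6.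

**Further compounds**

F1 | step 9 | (4-chloro-3,5-dimethoxyphenyl)boronic acid | COc1cc(B(O)O)cc(OC)c1Cl
F2 | step 9 | 1,3-dibromo-2-(4-chloro-3,5-dimethoxyphenoxy)-5-methoxybenzene | COc1cc(Br)c(Oc2cc(OC)c(Cl)c(OC)c2)c(Br)c1
F3 | step 10 | bis(pinacol boronate) of 8 (Bpin at C4 of both outer rings) | COCOc1c(OC)cc(Oc2c(OC)cc(B3OC(C)(C)C(C)(C)O3)cc2OC)c(-c2c(OC)cc(B3OC(C)(C)C(C)(C)O3)cc2OC)c1OC
F4 | step 10 | arm diphenol (hydroxyl at C4 of both outer rings of 8) | COCOc1c(OC)cc(Oc2c(OC)cc(O)cc2OC)c(-c2c(OC)cc(O)cc2OC)c1OC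
F5 | step 10 | 1,3-dimethoxy-2-(methoxymethoxy)-4-(2,4,6-trimethoxyphenyl)-5-(2,4,6-trimethoxyphenoxy)benzene | COCOc1c(OC)cc(Oc2c(OC)cc(OC)cc2OC)c(-c2c(OC)cc(OC)cc2OC)c1OC
F6 | step 10 | 2,6-dimethoxy-3-(2,4,6-trimethoxyphenyl)-4-(2,4,6-trimethoxyphenoxy)phenol | COc1cc(Oc2c(OC)cc(OC)cc2OC)c(-c2c(OC)cc(OC)cc2OC)c(OC)c1O
F7 | step 10 | 4-methoxy-2,6-bis[2,6-dimethoxy-3-(2,4,6-trimethoxyphenyl)-4-(2,4,6-trimethoxyphenoxy)phenoxy]benzaldehyde | COc1cc(Oc2c(OC)cc(Oc3c(OC)cc(OC)cc3OC)c(-c3c(OC)cc(OC)cc3OC)c2OC)c(C=O)c(Oc2c(OC)cc(Oc3c(OC)cc(OC)cc3OC)c(-c3c(OC)cc(OC)cc3OC)c2OC)c1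
F8 | step 10 | aryl formate from F7 | COc1cc(Oc2c(OC)cc(Oc3c(OC)cc(OC)cc3OC)c(-c3c(OC)cc(OC)cc3OC)c2OC)c(OC=O)c(Oc2c(OC)cc(Oc3c(OC)cc(OC)cc3OC)c(-c3c(OC)cc(OC)cc3OC)c2OC)c1
F9 | step 10 | 4-methoxy-2,6-bis[2,6-dimethoxy-3-(2,4,6-trimethoxyphenyl)-4-(2,4,6-trimethoxyphenoxy)phenoxy]phenol | COc1cc(Oc2c(OC)cc(Oc3c(OC)cc(OC)cc3OC)c(-c3c(OC)cc(OC)cc3OC)c2OC)c(O)c(Oc2c(OC)cc(Oc3c(OC)cc(OC)cc3OC)c(-c3c(OC)cc(OC)cc3OC)c2OC)c1
F10 | step 10 | nonadeca-O-methyl ether of the target | COc1cc(Oc2c(OC)cc(Oc3c(OC)cc(OC)cc3OC)c(-c3c(OC)cc(OC)cc3OC)c2OC)c(Oc2cc(OC)c(Cl)c(OC)c2)c(Oc2c(OC)cc(Oc3c(OC)cc(OC)cc3OC)c(-c3c(OC)cc(OC)cc3OC)c2OC)c1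
F11 | step 4 | [6-(2,6-dimethoxyphenoxy)-2,4-dimethoxy-3-(methoxymethoxy)phenyl]zinc chloride | Cl[Zn]c1c(OC)c(OCOC)c(OC)cc1Oc1c(OC)cccc1OC
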